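The runs were generated by integration on assumed constants, and the scatter is random.

Count per catalyst. Monday's flask repeats Tuesday's charge, so I need to know how far Tuesday's curve goes.

common to all: starting material 0.100 M
- Tuesday's: free catalyst 0.00200 M
- Friday's: free catalyst 0.00300 M
- Monday's: free catalyst 0.00200 M; time 44 min

| run | time / min | [target] / M |
|---|---|---|
| Tuesday's run | 0.26 | 0.0034 |
| Tuesday's run | 0.79 | 0.0101 |
| Tuesday's run | 1.5 | 0.0170 |
| Tuesday's run | 2.4 | 0.0236 |
| Tuesday's run | 3.4 | 0.0302 |
| Tuesday's run | 4.6 | 0.0341 |
| Tuesday's run | 5.9 | 0.0364 |
| Tuesday's run | 7.3 | 0.0380 |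
| Friday's run | 0.26 | 0.0049 |
| Friday's run | 0.79 | 0.0134 |
| Friday's run | 1.5 | 0.0236 |
| Friday's run | 2.4 | 0.0334 |
| Friday's run | 3.4 | 0.0401 |
| Friday's run | 4.6 | 0.0465 |
| Friday's run | 5.9 | 0.0498 |
| Friday's run | 7.3 | 0.0509 |

(each reading ± 5 × 10⁻⁴ M)

- Overall: starting material -> target, with free catalyst as catalyst.
- Constant volume, constant temperature.
- Readings of a species count what is bound in complexes too.
- An order is taken over about fifteen percent of the charge, up and down.

- reaction order in [free catalyst] at the outset, round the charge of the Tuesday's run, defined at two percent of the starting material turned into target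
- target in the Monday's run at 44 min, as a share of the starting material charged

My measure is the turnover number n, target over free catalyst charged: 19.0 at Tuesday's last reading. If the rate follows the catalyst charge, two flasks with equal starting material show equal n at equal early times. At the first reading, n is 1.70 on Tuesday and 1.63 on Friday, which reads as an order of 0.901.

But one early reading scatters. Order 1 asks Friday for 0.005100 M, and the reading misses that by 2.000 × 10⁻⁴ M, less than the 9.014 × 10⁻⁴ M scatter of that difference. So I keep order 1.

Next, where does Tuesday's n stop? Its last gain is 0.001600 M, and it is 0.696 of the gain before. Continuing that series gives n = 20.8. But that gain scatters by 7.071 × 10⁻⁴ M. So I go round once more with the earlier ratio, 0.590, and get n = 20.2. Taking the middle, I reckon target at 41.0% of the charge in Monday's flask.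

That holds only if the target stays once made, and I cannot compute this objection away. Tuesday's readings stop at 7.3 min, and the 44 min asked of Monday's flask is 6.03 times that time.

The forecast gives 0.85 and 41%, “allowing for a small slow tail”.

The flask gives order 1.0 and 12.3%.

    free catalyst + starting material ⇌ catalyst-substrate complex, settled at all times (95.30 M⁻¹)
    catalyst-substrate complex + starting material ⇌ doubly bound catalyst, settled at all times (10.10 M⁻¹)
    doubly bound catalyst → target + catalyst-substrate complex (14.40 min⁻¹)
    catalyst-substrate complex → spent catalyst + starting material (0.3246 min⁻¹)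
    target → decomposed product (0.04014 min⁻¹)

The target decomposes with a half-life of 17.3 min, shorter than the 44 min asked. Monday's n at that time is 6.13, below Tuesday's 19.0 at its last reading. Where 2% of the charge has turned, n grows by 6.49 min⁻¹ on Tuesday and 6.50 min⁻¹ on Friday, and Friday's rate is 1.5 times Tuesday's.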